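**Retrosynthetic overview**
1. The target is a 5,7-dihydroxy-6,8-diformylchroman trans-fused through C1/C10 to a ten-membered carbocycle; the two formyl groups and the free phenols and alcohol are revealed last.
2. The strategy rests on the C2–C3 bond of the carbocycle (ring C1–C10): C3 is the allylic CH2 at the methyl-bearing end of the Z C4=C5 alkene and C2 is an unfunctionalised CH2 on the ring-fusion carbon C1. Disconnection there gives a C2 α-phenylsulfonyl carbanion and a C3 (Z)-allylic chloride.
3. The chroman precursor comes from an acyclic triad: the pyran ring is closed by Pd-catalysed aryl–O coupling of the C10 tertiary alcohol, and the isobutyl group is set trans at Cb by allylsilane capture of the benzylic cation.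
4. C10 and C1 come from Sharpless epoxidation of an E-allylic alcohol and vinyl-cuprate opening at C1 (vinyl becomes C2); the chain comes from (R)-α-terpineol (C7 from the pool), with HWE for C10=C1 and Still–Gennari for Z C4=C5.
5. Ring order: pyran ring (step 15), then the ten-membered carbocycle (step 20); the arene is carried from step 10.

Key step: step 20

**Remarks on the chemistry.** Numbering: carbocycle C1–C10 (C1 ring-fusion CH, C10 the O-bearing quaternary carbon, C4 with its methyl and C5 the Z alkene, C7 the CH bearing the C11 carbinol), Cb the benzylic CH; chroman positions 2 (=C10), 3 (=C1), 4 (=Cb). Assumptions: the tertiary alcohol is carried as a tert-butyldimethylsilyl ether (sturdier than triethylsilyl towards the acidic and Lewis-acidic steps); minor alkene isomers from steps 3 and 5 are removed by chromatography; the carbinol centre at Cb in 17–23 is an epimer mixture that converges in step 16.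

**Route**

Step 1
Reactants: 1 (R)-α-terpineol
Product: 2 tert-butyldimethylsilyl ether of 1
Conditions: t-BuMe2SiOTf, 2,6-lutidine, CH2Cl2, 0 °C to rt
Reagents that add atoms: tert-butyldimethylsilyl trifluoromethanesulfonate, CC(C)(C)[Si](C)(C)OS(=O)(=O)C(F)(F)F
Why: O-silylation of the hindered tertiary alcohol needs the silyl triflate with a non-nucleophilic base, and the resulting tertiary silyl ether should survive every later step while C7 is untouched.

Step 2
Reactants: 2 silyl ether
Product: 4 keto acetal, via keto aldehyde 3 (not isolated)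
Conditions: O3, CH2Cl2/MeOH, −78 °C; Me2S, −78 °C to rt; then HC(OMe)3, PPTS (cat.), MeOH, rt
Reagents that add atoms: ozone, [O-][O+]=O; trimethyl orthoformate, COC(OC)OC
Why: Ozonolysis with reductive work-up cleaves the only alkene to the C10 methyl ketone and the C5 aldehyde, and acid-catalysed acetalisation then masks the aldehyde alone because aldehydes form dimethyl acetals far faster than methyl ketones.

Step 3
Reactants: 4 keto acetal; 5 triethyl phosphonoacetate
Product: 6 (E)-enoate acetal
Conditions: NaH, THF, 0 °C to 40 °C; minor Z isomer removed by chromatography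
Reagents that add atoms: none
Why: Horner–Wadsworth–Emmons olefination of the methyl ketone should favour the E trisubstituted enoate (ester trans to the longer chain), which fixes the C10=C1 geometry on which the stereospecific epoxidation and opening depend.

Step 4
Reactants: 6 (E)-enoate acetal
Product: 8 hydroxy aldehyde, via acetal alcohol 7 (not isolated)
Conditions: i-Bu2AlH, CH2Cl2, −78 °C, Rochelle-salt work-up; then PPTS (cat.), acetone/H2O, rt to 40 °C
Reagents that add atoms: water, O
Why: Hydride 1,2-reduction of the enoate gives the E allylic alcohol with the acetal intact, and mild transacetalisation then frees the C5 aldehyde without the stronger acid that could trigger a carbonyl–ene cyclisation onto the alkene.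

Step 5
Reactants: 8 hydroxy aldehyde; 9 ethyl 2-[bis(2,2,2-trifluoroethoxy)phosphoryl]propanoate
Product: 10 (2Z,8E)-dienoate alcohol
Conditions: KN(SiMe3)2, 18-crown-6, THF, −78 °C (anion of 9 preformed, then 8)
Reagents that add atoms: none
Why: Still–Gennari olefination with the trifluoroethyl phosphonate gives the Z trisubstituted enoate under kinetic control (ester carbon C3 cis to C6), and the weakly basic phosphonate anion leaves the free allylic alcohol alone.

Step 6
Reactants: 10 dienoate alcohol
Product: 11 epoxy alcohol
Conditions: Ti(OiPr)4 (cat.), D-(−)-diethyl tartrate, t-BuOOH, 4 Å molecular sieves, CH2Cl2, −20 °C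
Reagents that add atoms: tert-butyl hydroperoxide, CC(C)(C)OO
Why: Sharpless asymmetric epoxidation of this geraniol-type E allylic alcohol with the D-tartrate ligand should give the (2R,3R)-epoxy alcohol, setting C10 (R) and C1 under reagent control, while the enoate alkene, which is not an allylic alcohol, is not epoxidised.

Step 7
Reactants: 11 epoxy alcohol
Product: 12 vinyl diol
Conditions: CH2=CHMgBr (slow addition), CuI (cat.), THF/Et2O, −40 to −20 °C
Reagents that add atoms: vinylmagnesium bromide, C=C[Mg]Br
Why: Copper-catalysed Grignard opening of a 3,3-disubstituted 2,3-epoxy alcohol occurs by SN2 attack at the secondary carbon next to the carbinol (C1) with inversion while the C10–O bond is kept, so the vinyl group (future C2) is placed with the C10/C1 relative configuration of the target.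

Step 8
Reactants: 12 vinyl diol
Product: 13 α-vinyl aldehyde
Conditions: TEMPO (cat.), PhI(OAc)2, CH2Cl2, rt; used crude
Reagents that add atoms: none
Why: Oxoammonium oxidation converts the primary alcohol into the aldehyde (Cb) while the tertiary alcohol cannot be oxidised, and the nearly neutral conditions should leave the epimerisable β,γ-unsaturated centre C1 intact if the product is used at once.

Step 9
Reactants: 14 1-bromo-3,5-dimethoxybenzene
Product: 15 1-bromo-2-iodo-3,5-dimethoxybenzene
Conditions: N-iodosuccinimide, CF3CO2H (cat.), MeCN, rt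
Reagents that add atoms: N-iodosuccinimide, O=C1CCC(=O)N1I
Why: Electrophilic aromatic iodination goes ortho/para to the methoxy groups and should prefer the position between Br and OMe over the more hindered one between the two methoxy groups.

Step 10
Reactants: 13 α-vinyl aldehyde; 15 1-bromo-2-iodo-3,5-dimethoxybenzene
Product: 17 benzylic alcohol, via arylmagnesium chloride 16 (not isolated)
Conditions: 15, i-PrMgCl·LiCl, THF, −20 °C; LaCl3·2LiCl, then 13, −78 to −40 °C (excess 16; one equivalent is consumed by the tertiary OH)
Reagents that add atoms: none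
Why: Iodine–magnesium exchange is selective for C–I over C–Br and gives the ortho-bromoaryl Grignard reagent below the temperature of aryne formation, and its lanthanum-promoted 1,2-addition should outrun enolisation of the aldehyde; the new carbinol centre at Cb forms as an epimer mixture, which does not matter because it is ionised in step 16.

Step 11
Reactants: 17 benzylic alcohol
Product: 18 benzylic triethylsilyl ether
Conditions: Et3SiOTf, 2,6-lutidine, CH2Cl2, −78 °C
Reagents that add atoms: triethylsilyl trifluoromethanesulfonate, CC[Si](CC)(CC)OS(=O)(=O)C(F)(F)F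
Why: The secondary benzylic alcohol is silylated faster than the more hindered tertiary one, which prevents β-hydride loss from a palladium alkoxide in step 15 and provides the leaving group for step 16.

Step 12
Reactants: 18 benzylic triethylsilyl ether
Product: 20 primary alcohol, via aldehyde 19 (not isolated)
Conditions: OsO4 (cat.), NaIO4, 2,6-lutidine, dioxane/H2O, rt; then NaBH4, MeOH, 0 °C
Reagents that add atoms: sodium periodate, [Na+].[O-]I(=O)(=O)=O
Why: In this Lemieux–Johnson cleavage osmium tetroxide dihydroxylates the monosubstituted vinyl group much faster than the trisubstituted electron-poor enoate, periodate cleaves the diol and borohydride reduces the aldehyde at once, so the vinyl group becomes the C2 hydroxymethyl group without loss of configuration at C1.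

Step 13
Reactants: 20 primary alcohol
Product: 21 phenyl sulfide
Conditions: PhSSPh, n-Bu3P, THF, rt to 50 °C
Reagents that add atoms: diphenyl disulfide, c1ccc(cc1)SSc1ccccc1
Why: The phosphine–disulfide thioetherification (Hata reaction) activates only the primary alcohol as an alkoxyphosphonium ion, which thiolate displaces by SN2, and the tertiary alcohol stays free for step 15.

Step 14
Reactants: 21 phenyl sulfide
Product: 22 phenyl sulfone
Conditions: mCPBA (2.2 equiv), NaHCO3, CH2Cl2, 0 °C
Reagents that add atoms: 3-chloroperoxybenzoic acid, OOC(=O)c1cccc(Cl)c1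
Why: Peracid oxidation of the sulfide to the sulfone is much faster than any reaction of the electron-poor enoate or the arene, and the buffer protects the acid-labile benzylic silyl ether.

Step 15
Reactants: 22 phenyl sulfone
Product: 23 4-(triethylsilyloxy)chroman
Conditions: Pd(OAc)2 (cat.), 2-(di-tert-butylphosphino)-1,1′-binaphthyl, Cs2CO3, toluene, 80 °C
Reagents that add atoms: none
Why: Palladium-catalysed intramolecular aryl–oxygen coupling (Buchwald–Hartwig etherification) of the aryl bromide with the tertiary alcohol, which has no hydrogen on the carbinol carbon, closes the pyran ring, and C10 keeps its configuration because the C10–O bond is not broken.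

Step 16
Reactants: 23 4-(triethylsilyloxy)chroman
Product: 24 trans-4-(2-methylallyl)chroman
Conditions: 2-methylallyltrimethylsilane, Me3SiOTf (cat.), CH2Cl2, −78 °C
Reagents that add atoms: trimethyl(2-methylallyl)silane, CC(=C)C[Si](C)(C)C
Why: In this Hosomi–Sakurai-type SN1 substitution the silyl triflate ionises the benzylic silyl ether to a cation stabilised by the ring oxygen and the 5- and 7-methoxy groups, and the allylsilane should attack the face anti to the CH2SO2Ph group on C1, which sets Cb trans to C1 from both epimers of 23.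

Step 17
Reactants: 24 trans-4-(2-methylallyl)chroman
Product: 25 4-isobutylchroman ester
Conditions: H2 (1 atm), RhCl(PPh3)3 (cat.), toluene/EtOH, rt
Reagents that add atoms: none
Why: Homogeneous hydrogenation over the rhodium phosphine complex reduces the unhindered 1,1-disubstituted alkene and leaves the trisubstituted conjugated Z-enoate alone, which turns the methallyl into the isobutyl group.

Step 18
Reactants: 25 4-isobutylchroman ester
Product: 26 (Z)-allylic alcohol
Conditions: i-Bu2AlH, CH2Cl2, −78 °C
Reagents that add atoms: none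
Why: 1,2-Reduction of the unsaturated ester by the aluminium hydride gives the primary allylic alcohol with the Z geometry retained, and the sulfone, aryl ethers and silyl ether are inert.

Step 19
Reactants: 26 (Z)-allylic alcohol
Product: 27 (Z)-allylic chloride
Conditions: PPh3, CCl4, CH2Cl2, rt to 40 °C
Reagents that add atoms: carbon tetrachloride, ClC(Cl)(Cl)Cl
Why: Appel chlorination proceeds by SN2 displacement of the alkoxyphosphonium ion at the primary carbon, which converts primary allylic alcohols into chlorides without allylic transposition or Z/E isomerisation.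

Step 20
Reactants: 27 (Z)-allylic chloride
Product: 28 C2-phenylsulfonyl macrocycle (C2 epimers)
Conditions: KN(SiMe3)2 (1.5 equiv), THF, 0 °C; 27 added by syringe pump over several hours, final concentration about 0.002 M
Reagents that add atoms: none
Why: The amide base removes a proton from C2, the CH2 next to the sulfone, and the α-sulfonyl carbanion displaces chloride from the primary allylic carbon C3 in an intramolecular SN2 alkylation that forms the C2–C3 bond; the closest known reaction type is the macrocyclisation of sulfone-stabilised carbanions with allylic halides used for ten- to fourteen-membered terpenoid carbocycles. The ten-membered carbocycle (C1 to C10) closes in the 10-exo-tet mode, with the chloride outside the new ring. No stereocentre of the target is formed: C2 becomes a sulfone-bearing stereocentre without control and both epimers converge in step 21, while C1, C7, C10 and Cb are not touched. The step needs SN2 over SN2′ attack and ring closure over intermolecular alkylation; the primary terminus C3 is unhindered whereas attack at C5 would lead through an eight-membered transition state to a more crowded centre, and slow addition at high dilution keeps the carbanion concentration low. The all-trans chroman favours the conformer in which the C1–C2 and C10–C9 bonds are both equatorial and therefore gauche, because the diaxial conformer would suffer a 1,3-diaxial contact between the C9 chain and the isobutyl group, so the reacting ends are held close. The Z geometry of the C4=C5 alkene, set in step 5, takes no part in bond making and should be retained, and no other acidic or electrophilic site remains (the ester was reduced in step 18 and the tertiary alcohol is silylated).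

Step 21
Reactants: 28 C2-phenylsulfonyl macrocycle
Product: 29 macrocyclic dimethoxychroman
Conditions: Mg turnings, MeOH, rt to 50 °C
Reagents that add atoms: none
Why: Reductive desulfonylation by electron transfer from magnesium cleaves the C2–S bond and methanol protonates C2, so both C2 epimers converge on one compound while the isolated trisubstituted alkene, aryl ethers and silyl ether are not reduced.

Step 22
Reactants: 29 macrocyclic dimethoxychroman
Product: 31 6-carbaldehyde, via aryllithium 30 (not isolated)
Conditions: n-BuLi, TMEDA, THF, 0 °C; then DMF, −78 to 0 °C; aq NH4Cl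
Reagents that add atoms: N,N-dimethylformamide, CN(C)C=O
Why: Directed ortho-metalation removes the arene proton at C6, the position flanked by both methoxy groups, and the aryllithium is formylated by DMF, which places the first aldehyde regioselectively.

Step 23
Reactants: 31 6-carbaldehyde
Product: 32 5,7-dihydroxy-6-carbaldehyde
Conditions: MgI2·OEt2, toluene, 80 °C; aq NH4Cl
Reagents that add atoms: none
Why: Magnesium iodide cleaves aryl methyl ethers that can chelate through an ortho carbonyl group, and both methoxy groups flank the C6 aldehyde, so both phenols are freed while the silyl ether and alkene remain.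

Step 24
Reactants: 32 5,7-dihydroxy-6-carbaldehyde
Product: 33 6,8-dicarbaldehyde silyl ether
Conditions: POCl3, DMF, MeCN, 0 °C to rt; then aq NaOAc
Reagents that add atoms: N,N-dimethylformamide, CN(C)C=O; water, O
Why: In this Vilsmeier–Haack formylation the chloroiminium ion attacks C8, the only free ring position, which is activated by the ortho and para phenolic oxygens as in the diformylation of phloroglucinols, and hydrolysis gives the second aldehyde with the tertiary alcohol still protected.

Step 25
Reactants: 33 6,8-dicarbaldehyde silyl ether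
Product: 34 target CNP0570248.1
Conditions: HF·pyridine, pyridine, THF, 0 °C to rt
Reagents that add atoms: none
Why: Fluoride cleaves the Si–O bond of the tertiary silyl ether under buffered conditions that should not dehydrate the tertiary alcohol or disturb the Z alkene, which gives the target.

**Compound list**

1 | (R)-α-terpineol, (R)-2-(4-methylcyclohex-3-en-1-yl)propan-2-ol | CC1=CC[C@@H](CC1)C(C)(C)O | starting material
2 | (R)-tert-butyldimethyl{[2-(4-methylcyclohex-3-en-1-yl)propan-2-yl]oxy}silane | CC1=CC[C@@H](CC1)C(C)(C)O[Si](C)(C)C(C)(C)C | intermediate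
3 | (R)-3-[2-(tert-butyldimethylsilyloxy)propan-2-yl]-6-oxoheptanal | O=CC[C@H](C(C)(C)O[Si](C)(C)C(C)(C)C)CCC(C)=O | intermediate (not isolated)
4 | (R)-5-[2-(tert-butyldimethylsilyloxy)propan-2-yl]-7,7-dimethoxyheptan-2-one | COC(OC)C[C@H](C(C)(C)O[Si](C)(C)C(C)(C)C)CCC(C)=O | intermediate
5 | triethyl phosphonoacetate | CCOC(=O)CP(=O)(OCC)OCC | starting material
6 | ethyl (2E,6R)-6-[2-(tert-butyldimethylsilyloxy)propan-2-yl]-8,8-dimethoxy-3-methyloct-2-enoate | COC(OC)C[C@H](C(C)(C)O[Si](C)(C)C(C)(C)C)CC/C(C)=C/C(=O)OCC | intermediate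
7 | (2E,6R)-6-[2-(tert-butyldimethylsilyloxy)propan-2-yl]-8,8-dimethoxy-3-methyloct-2-en-1-ol | COC(OC)C[C@H](C(C)(C)O[Si](C)(C)C(C)(C)C)CC/C(C)=C/CO | intermediate (not isolated)
8 | (3R,6E)-3-[2-(tert-butyldimethylsilyloxy)propan-2-yl]-8-hydroxy-6-methyloct-6-enal | O=CC[C@H](C(C)(C)O[Si](C)(C)C(C)(C)C)CC/C(C)=C/CO | intermediate
9 | ethyl 2-[bis(2,2,2-trifluoroethoxy)phosphoryl]propanoate | CCOC(=O)C(C)P(=O)(OCC(F)(F)F)OCC(F)(F)F | starting material
10 | ethyl (2Z,5R,8E)-5-[2-(tert-butyldimethylsilyloxy)propan-2-yl]-10-hydroxy-2,8-dimethyldeca-2,8-dienoate | CCOC(=O)/C(C)=C\C[C@H](C(C)(C)O[Si](C)(C)C(C)(C)C)CC/C(C)=C/CO | intermediate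
11 | ethyl (2Z,5R)-5-[2-(tert-butyldimethylsilyloxy)propan-2-yl]-7-[(2R,3R)-3-(hydroxymethyl)-2-methyloxiran-2-yl]-2-methylhept-2-enoate | CCOC(=O)/C(C)=C\C[C@H](C(C)(C)O[Si](C)(C)C(C)(C)C)CC[C@@]1(C)O[C@@H]1CO | intermediate
12 | ethyl (2Z,5R,8R,9S)-5-[2-(tert-butyldimethylsilyloxy)propan-2-yl]-8-hydroxy-9-(hydroxymethyl)-2,8-dimethylundeca-2,10-dienoate | CCOC(=O)/C(C)=C\C[C@H](C(C)(C)O[Si](C)(C)C(C)(C)C)CC[C@@](C)(O)[C@@H](C=C)CO | intermediate
13 | aldehyde of 12 (CH2OH on C1 oxidised to the Cb aldehyde; C7, C10, C1 unchanged) | CCOC(=O)/C(C)=C\C[C@H](C(C)(C)O[Si](C)(C)C(C)(C)C)CC[C@@](C)(O)[C@@H](C=C)C=O | intermediate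
14 | 1-bromo-3,5-dimethoxybenzene | COc1cc(Br)cc(OC)c1 | starting material
15 | 1-bromo-2-iodo-3,5-dimethoxybenzene | COc1cc(OC)c(I)c(Br)c1 | intermediate
16 | (2-bromo-4,6-dimethoxyphenyl)magnesium chloride (LiCl complex) | COc1cc(OC)c([Mg]Cl)c(Br)c1 | intermediate (not isolated)
17 | benzylic alcohol: 13 with the 2-bromo-4,6-dimethoxyphenyl group added to Cb (both Cb epimers) | CCOC(=O)/C(C)=C\C[C@H](C(C)(C)O[Si](C)(C)C(C)(C)C)CC[C@@](C)(O)[C@@H](C=C)C(O)c1c(Br)cc(OC)cc1OC | intermediate
18 | benzylic triethylsilyl ether of 17 | CCOC(=O)/C(C)=C\C[C@H](C(C)(C)O[Si](C)(C)C(C)(C)C)CC[C@@](C)(O)[C@@H](C=C)C(O[Si](CC)(CC)CC)c1c(Br)cc(OC)cc1OC | intermediate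
19 | C2 aldehyde from cleavage of the vinyl group of 18 | CCOC(=O)/C(C)=C\C[C@H](C(C)(C)O[Si](C)(C)C(C)(C)C)CC[C@@](C)(O)[C@@H](C=O)C(O[Si](CC)(CC)CC)c1c(Br)cc(OC)cc1OC | intermediate (not isolated)
20 | C2 primary alcohol | CCOC(=O)/C(C)=C\C[C@H](C(C)(C)O[Si](C)(C)C(C)(C)C)CC[C@@](C)(O)[C@@H](CO)C(O[Si](CC)(CC)CC)c1c(Br)cc(OC)cc1OC | intermediate
21 | C2 phenyl sulfide | CCOC(=O)/C(C)=C\C[C@H](C(C)(C)O[Si](C)(C)C(C)(C)C)CC[C@@](C)(O)[C@@H](CSc1ccccc1)C(O[Si](CC)(CC)CC)c1c(Br)cc(OC)cc1OC | intermediate
22 | C2 phenyl sulfone | CCOC(=O)/C(C)=C\C[C@H](C(C)(C)O[Si](C)(C)C(C)(C)C)CC[C@@](C)(O)[C@@H](CS(=O)(=O)c1ccccc1)C(O[Si](CC)(CC)CC)c1c(Br)cc(OC)cc1OC | intermediate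
23 | (2R,3S)-5,7-dimethoxy-2-methyl-3-(phenylsulfonylmethyl)-4-(triethylsilyloxy)chroman carrying the (Z)-enoate arm on C2 (both C4 epimers) | CCOC(=O)/C(C)=C\C[C@H](C(C)(C)O[Si](C)(C)C(C)(C)C)CC[C@@]2(C)Oc3cc(OC)cc(OC)c3C(O[Si](CC)(CC)CC)[C@@H]2CS(=O)(=O)c4ccccc4 | intermediate
24 | (2R,3S,4S)-4-(2-methylallyl) analogue of 23 (3,4-trans) | CCOC(=O)/C(C)=C\C[C@H](C(C)(C)O[Si](C)(C)C(C)(C)C)CC[C@@]2(C)Oc3cc(OC)cc(OC)c3[C@@H](CC(C)=C)[C@@H]2CS(=O)(=O)c4ccccc4 | intermediate
25 | (2R,3S,4S)-4-isobutylchroman (Z)-enoate | CCOC(=O)/C(C)=C\C[C@H](C(C)(C)O[Si](C)(C)C(C)(C)C)CC[C@@]2(C)Oc3cc(OC)cc(OC)c3[C@@H](CC(C)C)[C@@H]2CS(=O)(=O)c4ccccc4 | intermediate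
26 | (Z)-allylic alcohol from 25 | OC/C(C)=C\C[C@H](C(C)(C)O[Si](C)(C)C(C)(C)C)CC[C@@]2(C)Oc3cc(OC)cc(OC)c3[C@@H](CC(C)C)[C@@H]2CS(=O)(=O)c4ccccc4 | intermediate
27 | (2R,3S,4S)-2-[(3R,5Z)-7-chloro-3-(2-(tert-butyldimethylsilyloxy)propan-2-yl)-6-methylhept-5-en-1-yl]-4-isobutyl-5,7-dimethoxy-2-methyl-3-(phenylsulfonylmethyl)chroman (key-step precursor) | ClC/C(C)=C\C[C@H](C(C)(C)O[Si](C)(C)C(C)(C)C)CC[C@@]2(C)Oc3cc(OC)cc(OC)c3[C@@H](CC(C)C)[C@@H]2CS(=O)(=O)c4ccccc4 | intermediate
28 | C2-phenylsulfonyl macrocycle, silyl and methyl ethers in place (key-step product, C2 epimers) | C/C1=C/C[C@H](C(C)(C)O[Si](C)(C)C(C)(C)C)CC[C@@]2(C)Oc3cc(OC)cc(OC)c3[C@@H](CC(C)C)[C@@H]2C(S(=O)(=O)c4ccccc4)C1 | intermediate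
29 | desulfonylated macrocyclic 5,7-dimethoxychroman | C/C1=C/C[C@H](C(C)(C)O[Si](C)(C)C(C)(C)C)CC[C@@]2(C)Oc3cc(OC)cc(OC)c3[C@@H](CC(C)C)[C@@H]2CC1 | intermediate
30 | C6 aryllithium of 29 | C/C1=C/C[C@H](C(C)(C)O[Si](C)(C)C(C)(C)C)CC[C@@]2(C)Oc3cc(OC)c([Li])c(OC)c3[C@@H](CC(C)C)[C@@H]2CC1 | intermediate (not isolated)
31 | 5,7-dimethoxy-6-carbaldehyde | C/C1=C/C[C@H](C(C)(C)O[Si](C)(C)C(C)(C)C)CC[C@@]2(C)Oc3cc(OC)c(C=O)c(OC)c3[C@@H](CC(C)C)[C@@H]2CC1 | intermediate
32 | 5,7-dihydroxy-6-carbaldehyde | C/C1=C/C[C@H](C(C)(C)O[Si](C)(C)C(C)(C)C)CC[C@@]2(C)Oc3cc(O)c(C=O)c(O)c3[C@@H](CC(C)C)[C@@H]2CC1 | intermediate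
33 | 5,7-dihydroxy-6,8-dicarbaldehyde, tertiary silyl ether | C/C1=C/C[C@H](C(C)(C)O[Si](C)(C)C(C)(C)C)CC[C@@]2(C)Oc3c(C=O)c(O)c(C=O)c(O)c3[C@@H](CC(C)C)[C@@H]2CC1 | intermediate
34 | CNP0570248.1 | C/C1=C/C[C@H](C(C)(C)O)CC[C@@]2(C)Oc3c(C=O)c(O)c(C=O)c(O)c3[C@@H](CC(C)C)[C@@H]2CC1 | target

**Step count.** 25 steps in total; the longest linear sequence is 24 steps (1 to 34 through steps 1–8 and 10–25; step 9 is a one-step side branch).

**Steps most likely to fail**

Step 20 (ring closure). The carbanion carbon C2 sits next to the ring-fusion carbon and its branched neighbours, so closure may be slow and intermolecular alkylation (oligomerisation) or base-induced loss of HCl from the allylic chloride may overtake it. Fallback: keep the sulfone alkylation for the C2–C3 bond but run it intermolecularly, and close the ring by metathesis at C4=C5. It sets out from 25: Lemieux–Johnson cleavage of the enoate alkene (OsO4 cat., NaIO4) would give the C5 aldehyde F1, and Wittig methylenation (Ph3P=CH2) the terminal alkene F2. Deprotonation of the sulfone (n-BuLi) and alkylation with 3-chloro-2-methylpropene would give the diene F3. Ring-closing metathesis with the second-generation Grubbs catalyst at high dilution should then form the trisubstituted C4=C5 alkene, Z being favoured in a ten-membered ring, and comes back to the route at 28.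

Step 16 (trans isobutyl precursor). After ionisation the benzylic cation may lose the C1 proton (E1, giving the 2H-chromene and erasing C1), or the silane may add from the face syn to the C1 substituent. Fallback: form the Cb–C bond through a benzylic radical/organonickel species instead of a free cation. It sets out from 23: selective removal of the benzylic silyl group (HF·pyridine, 0 °C) would give the chroman-4-ol F4, which is converted in situ (MsCl, Et3N, LiCl, −20 °C) into the benzylic chloride F5. Nickel-catalysed Negishi coupling with isobutylzinc bromide (NiBr2·diglyme, 4,4′-di-tert-butyl-2,2′-bipyridine, DMA) would deliver the isobutyl group directly, with capture expected anti to the C1 substituent. It comes back at 25 and makes step 17 unnecessary.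

Step 10 (aryl addition). The hindered aryl Grignard reagent may deprotonate the α-vinyl aldehyde (enolisation, then epimerisation of C1 or conjugation), or the magnesium aldolate may undergo retro-aldol cleavage. Fallback: add the aryl group before the epoxide is opened, when no enolisable centre or free β-hydroxyl exists. It sets out from 11: oxidation (SO3·pyridine, DMSO, i-Pr2NEt) would give the epoxy aldehyde F6, and addition of 16 the epoxy carbinol F7 (Cb epimers). Copper-catalysed vinylmagnesium bromide opening at C1, now directed by the secondary carbinol, then comes back to the route at 17.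

**Further compounds**

F1 | step 20 | C5 aldehyde from cleavage of the enoate of 25 | O=CC[C@H](C(C)(C)O[Si](C)(C)C(C)(C)C)CC[C@@]2(C)Oc3cc(OC)cc(OC)c3[C@@H](CC(C)C)[C@@H]2CS(=O)(=O)c4ccccc4
F2 | step 20 | terminal alkene (C5=CH2) | C=CC[C@H](C(C)(C)O[Si](C)(C)C(C)(C)C)CC[C@@]2(C)Oc3cc(OC)cc(OC)c3[C@@H](CC(C)C)[C@@H]2CS(=O)(=O)c4ccccc4
F3 | step 20 | C2-(2-methylallyl) sulfone diene | C=CC[C@H](C(C)(C)O[Si](C)(C)C(C)(C)C)CC[C@@]2(C)Oc3cc(OC)cc(OC)c3[C@@H](CC(C)C)[C@@H]2C(CC(C)=C)S(=O)(=O)c4ccccc4
F4 | step 16 | chroman-4-ol from 23 | CCOC(=O)/C(C)=C\C[C@H](C(C)(C)O[Si](C)(C)C(C)(C)C)CC[C@@]2(C)Oc3cc(OC)cc(OC)c3C(O)[C@@H]2CS(=O)(=O)c4ccccc4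
F5 | step 16 | 4-chlorochroman | CCOC(=O)/C(C)=C\C[C@H](C(C)(C)O[Si](C)(C)C(C)(C)C)CC[C@@]2(C)Oc3cc(OC)cc(OC)c3C(Cl)[C@@H]2CS(=O)(=O)c4ccccc4
F6 | step 10 | epoxy aldehyde from 11 | CCOC(=O)/C(C)=C\C[C@H](C(C)(C)O[Si](C)(C)C(C)(C)C)CC[C@@]1(C)O[C@@H]1C=O
F7 | step 10 | epoxy benzylic carbinol | CCOC(=O)/C(C)=C\C[C@H](C(C)(C)O[Si](C)(C)C(C)(C)C)CC[C@@]1(C)O[C@@H]1C(O)c2c(Br)cc(OC)cc2OC
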